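**Plan**

1. Retrosynthesis: the two phenols are unmasked last (C5–OH from a methyl ether, C5'–OH from a tosylate). Ring C is then cut at O1–C8a to give an open 1,3-diketone, and the diketone is cut at C2–C3 into a ring A methyl ketone and a ring B methyl ester. The C5'–O bond of that ester goes back to a C–H bond.
2. Forward: the ring B ester is hydroxylated at C5' and tosylated, then joined to the ring A ketone by a Claisen condensation (C2–C3). Ring C, the only ring that is made, closes last by anodic C–H etherification (O1–C8a); rings A and B are bought.
3. Enabling feature: C8a is the only unsubstituted carbon of ring A ortho to the acyl-bearing C4a. It lies para to the C6 methoxy group, which stabilises the cationic σ-complex, and the enol oxygen on C2 reaches it through a six-membered transition state. The sulfonate on ring B keeps that ring out of the oxidation.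
4. Stereochemistry: the target has no stereocenter and no configured double bond, so nothing has to be controlled.

Key step: step 4

Remark on the chemistry: the ring B phenol is carried as a p-toluenesulfonate, which has no acidic α-hydrogen and so cannot fragment to a sulfene under the enolate conditions of step 3; compounds 1 and 5 are taken to be commercial.

**Route**

Step 1
Reactants: 1 methyl 2,3-dimethoxybenzoate
Product: 3 methyl 5-hydroxy-2,3-dimethoxybenzoate, via aryl pinacol boronate 2 (not isolated)
Conditions: [Ir(OMe)(cod)]2 (cat.), 4,4'-di-tert-butyl-2,2'-bipyridine, B2pin2 (1.0 equiv), THF, 80 °C; then KHSO5 (as Oxone, 2KHSO5·KHSO4·K2SO4), acetone/H2O, rt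
Reagents that add atoms: bis(pinacolato)diboron, CC1(C)OB(OC1(C)C)B1OC(C)(C)C(C)(C)O1 (boron of 2); potassium peroxymonosulfate, [K+].[O-]S(=O)(=O)OO (oxygen of the new hydroxyl)
Why: Iridium-catalysed C–H borylation is governed by sterics and C5–H is the only ring C–H of 1 without an ortho substituent, so the boronate should form there alone, and ipso-oxidation of the aryl boronate by KHSO5 should then give the phenol with the ester untouched.

Step 2
Reactants: 3 methyl 5-hydroxy-2,3-dimethoxybenzoate
Product: 4 methyl 2,3-dimethoxy-5-(tosyloxy)benzoate
Conditions: TsCl, Et3N, DMAP (cat.), CH2Cl2, 0 °C to rt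
Reagents that add atoms: p-toluenesulfonyl chloride, Cc1ccc(cc1)S(Cl)(=O)=O
Why: DMAP-catalysed O-sulfonylation of a phenol should be clean, and the resulting aryl tosylate withdraws electron density from ring B and is stable to the enolate, anodic and Lewis-acidic conditions that follow.

Step 3
Reactants: 4 methyl 2,3-dimethoxy-5-(tosyloxy)benzoate; 5 1-(2,3,4-trimethoxyphenyl)ethanone
Product: 6 3,4-dimethoxy-5-[3-oxo-3-(2,3,4-trimethoxyphenyl)propanoyl]phenyl 4-methylbenzenesulfonate
Conditions: 5, LiN(SiMe3)2 (2.2 equiv), THF, −78 °C; then 4, −78 °C to rt; aq. NH4Cl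
Reagents that add atoms: none
Why: In this crossed Claisen condensation the preformed lithium enolate of 5 acylates the non-enolisable methyl ester 4, and deprotonation of the 1,3-diketone by the second equivalent of base drives the reaction forward while the tosylate should survive.

Step 4
Reactants: 6 3,4-dimethoxy-5-[3-oxo-3-(2,3,4-trimethoxyphenyl)propanoyl]phenyl 4-methylbenzenesulfonate
Product: 7 3,4-dimethoxy-5-(5,6,7-trimethoxy-4-oxo-4H-chromen-2-yl)phenyl 4-methylbenzenesulfonate
Conditions: graphite anode, Pt cathode, undivided cell, constant current (about 2.2 F per mol), n-Bu4NBF4, (CF3)2CHOH (HFIP), rt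
Reagents that add atoms: none
Why: Proposed new method: at the graphite anode the 2,3,4-trimethoxybenzoyl enol unit, the most electron-rich π system of 6, should lose one electron, the oxygen on the ring B-bearing enol carbon should add to the free ortho carbon of the ring A radical cation, and a second electron transfer with loss of two protons should restore aromaticity and give the pyrone, while hydrogen is evolved at the cathode. The closest known reaction types are anodic dehydrogenative C–O cyclisations (lactonisation of biaryl-2-carboxylic acids to benzocoumarins, closure of anilides to benzoxazoles) and the FeCl3-mediated oxidative closure of α-aryl ketones to benzofurans through the enol oxygen. Ring C closes in a 6-endo-trig mode, the C4a–C8a bond of the arene lying inside the new ring, and no stereocenter is formed. The step needs closure on ring A and not on ring B: the tosyloxy group raises the oxidation potential of ring B, whereas ring A carries three donor groups and its σ-complex at C8a is stabilised by the para methoxy group. It also needs C–H substitution instead of ipso attack at the methoxy-bearing ortho carbon: only the adduct at the C–H carbon can be made irreversible by a second oxidation and proton loss, the ipso adduct being able to revert. HFIP stabilises the radical cation, opens the internal hydrogen bond of the enol so that its oxygen can turn toward ring A, and by hydrogen bonding to the pyrone carbonyl of 7 should protect the product from further oxidation.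

Step 5
Reactants: 7 3,4-dimethoxy-5-(5,6,7-trimethoxy-4-oxo-4H-chromen-2-yl)phenyl 4-methylbenzenesulfonate
Product: 8 3-(5-hydroxy-6,7-dimethoxy-4-oxo-4H-chromen-2-yl)-4,5-dimethoxyphenyl 4-methylbenzenesulfonate
Conditions: BCl3 (2 equiv), CH2Cl2, −78 to 0 °C; then H2O
Reagents that add atoms: none
Why: In this chelation-controlled ether cleavage BCl3 binds the C4 carbonyl and the peri C5 methoxy oxygen in a six-membered chelate and chloride removes that methyl group alone, a standard selective 5-O-demethylation of polymethoxyflavones that leaves the aryl sulfonate and the other methyl ethers in place.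

Step 6
Reactants: 8 3-(5-hydroxy-6,7-dimethoxy-4-oxo-4H-chromen-2-yl)-4,5-dimethoxyphenyl 4-methylbenzenesulfonate
Product: 9 2-(5-hydroxy-2,3-dimethoxyphenyl)-5-hydroxy-6,7-dimethoxy-4H-chromen-4-one (the target)
Conditions: KOH, 1,4-dioxane/H2O, 70 °C; then aq. HCl
Reagents that add atoms: none
Why: Alkaline hydrolysis of the aryl sulfonate by hydroxide attack at sulfur should free the ring B phenol, the C5 phenoxide present under these conditions donating into the pyrone carbonyl and so making C2 a poor acceptor for hydroxide, and the absence of an alcohol co-solvent avoiding an alkyl tosylate that could alkylate the phenoxides.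

**Compound list**

1 | methyl 2,3-dimethoxybenzoate | COC(=O)c1cccc(OC)c1OC | starting material
2 | methyl 2,3-dimethoxy-5-(4,4,5,5-tetramethyl-1,3,2-dioxaborolan-2-yl)benzoate | COC(=O)c1cc(B2OC(C)(C)C(C)(C)O2)cc(OC)c1OC | intermediate
3 | methyl 5-hydroxy-2,3-dimethoxybenzoate | COC(=O)c1cc(O)cc(OC)c1OC | intermediate
4 | methyl 2,3-dimethoxy-5-(tosyloxy)benzoate | COC(=O)c1cc(OS(=O)(=O)c2ccc(C)cc2)cc(OC)c1OC | intermediate
5 | 1-(2,3,4-trimethoxyphenyl)ethanone | CC(=O)c1ccc(OC)c(OC)c1OC | starting material
6 | 3,4-dimethoxy-5-[3-oxo-3-(2,3,4-trimethoxyphenyl)propanoyl]phenyl 4-methylbenzenesulfonate | COc1ccc(C(=O)CC(=O)c2cc(OS(=O)(=O)c3ccc(C)cc3)cc(OC)c2OC)c(OC)c1OC | intermediate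
7 | 3,4-dimethoxy-5-(5,6,7-trimethoxy-4-oxo-4H-chromen-2-yl)phenyl 4-methylbenzenesulfonate | COc1cc(OS(=O)(=O)c2ccc(C)cc2)cc(-c2cc(=O)c3c(OC)c(OC)c(OC)cc3o2)c1OC | intermediate
8 | 3-(5-hydroxy-6,7-dimethoxy-4-oxo-4H-chromen-2-yl)-4,5-dimethoxyphenyl 4-methylbenzenesulfonate | COc1cc(OS(=O)(=O)c2ccc(C)cc2)cc(-c2cc(=O)c3c(O)c(OC)c(OC)cc3o2)c1OC | intermediate
9 | 2-(5-hydroxy-2,3-dimethoxyphenyl)-5-hydroxy-6,7-dimethoxy-4H-chromen-4-one | COc1cc(O)cc(-c2cc(=O)c3c(O)c(OC)c(OC)cc3o2)c1OC | target

**Step count and risks**

Total step count: 6. Longest linear sequence: 6 steps (1 to 9); ketone 5 enters at step 3.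

Steps most likely to fail:

Step 4 (proposed new method). The radical cation may be consumed before the enol oxygen reaches C8a: by oxidation at the enol carbon with dimerisation or capture of solvent, by ipso attack at the methoxy-bearing ortho carbon with loss of methanol, or by further oxidation of the product. The fallback uses known chemistry and buys the O1–C8a bond with the starting material. It sets out from ester 4, which is condensed with commercial 1-(6-hydroxy-2,3,4-trimethoxyphenyl)ethanone F1 (LiN(SiMe3)2, 3.3 equiv, THF, −78 °C to rt) to give the ortho-hydroxyaryl diketone 3-[3-(6-hydroxy-2,3,4-trimethoxyphenyl)-3-oxopropanoyl]-4,5-dimethoxyphenyl 4-methylbenzenesulfonate F2. Acid-catalysed cyclodehydration (cat. H2SO4, AcOH, 100 °C) should then close ring C, and the fallback comes back to the route at flavone 7.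

Step 5. Ether cleavage may not stop at the chelated C5 methoxy group: once the boron chelate has formed, the neighbouring C6 methyl ether can be cleaved as well, so that mono-demethylation cannot be held. The fallback gives up selectivity in the cleavage and recovers it in an alkylation. It sets out from 7, which is driven with excess BCl3 (CH2Cl2, rt) to the catechol 3-(5,6-dihydroxy-7-methoxy-4-oxo-4H-chromen-2-yl)-4,5-dimethoxyphenyl 4-methylbenzenesulfonate F3. Methylation with MeI (1.05 equiv) and K2CO3 in acetone should then take place at O6 alone, because the C5 hydroxyl is held back by its hydrogen bond to the C4 carbonyl, and the fallback comes back at 8.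

Step 6. Hydroxide may add to C2 and open ring C, with retro-Claisen cleavage of the resulting diketone, faster than it attacks the sulfonyl sulfur. The fallback avoids hydrolysis and uses the tosylate as a pseudohalide. It sets out from 8: oxidative addition of the C–OTs bond to zerovalent palladium and borylation (Pd(OAc)2, XPhos, B2pin2, KOAc, 1,4-dioxane, 100 °C) should give 2-[2,3-dimethoxy-5-(4,4,5,5-tetramethyl-1,3,2-dioxaborolan-2-yl)phenyl]-5-hydroxy-6,7-dimethoxy-4H-chromen-4-one F4. Mild ipso-oxidation (NaBO3·4H2O, THF/H2O, rt) then returns the phenol on the same carbon, and the fallback comes back at the target 9.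

Further compounds
F1 | step 4 | 1-(6-hydroxy-2,3,4-trimethoxyphenyl)ethanone | CC(=O)c1c(O)cc(OC)c(OC)c1OC
F2 | step 4 | 3-[3-(6-hydroxy-2,3,4-trimethoxyphenyl)-3-oxopropanoyl]-4,5-dimethoxyphenyl 4-methylbenzenesulfonate | COc1cc(O)c(C(=O)CC(=O)c2cc(OS(=O)(=O)c3ccc(C)cc3)cc(OC)c2OC)c(OC)c1OC
F3 | step 5 | 3-(5,6-dihydroxy-7-methoxy-4-oxo-4H-chromen-2-yl)-4,5-dimethoxyphenyl 4-methylbenzenesulfonate | COc1cc(OS(=O)(=O)c2ccc(C)cc2)cc(-c2cc(=O)c3c(O)c(O)c(OC)cc3o2)c1OC
F4 | step 6 | 2-[2,3-dimethoxy-5-(4,4,5,5-tetramethyl-1,3,2-dioxaborolan-2-yl)phenyl]-5-hydroxy-6,7-dimethoxy-4H-chromen-4-one | COc1cc(B2OC(C)(C)C(C)(C)O2)cc(-c2cc(=O)c3c(O)c(OC)c(OC)cc3o2)c1OC
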